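Retrosynthetic cuts, in order: the two O–CH3 bonds at O7 and O7'; the C3(unit B)–O bond to unit A (umbelliferone); the C3–Br bond; both C4–C4a bonds (units B and C) at once; the two aryl ester C–O bonds; the C8–C8' biaryl bond.
Enabling feature: without the C3–O substituent, units B and C are the same 7-oxygenated coumarin joined C8 to C8', a C2-symmetric 8,8'-bicoumarin. In each benzene ring C4a is the only free carbon ortho to O1, and it lies para to O7.
Forward order: the biaryl bond is made first on 3-methoxyphenol, before any lactone exists. The pyranone rings of units B and C then close in one operation, followed by C3 bromination of one half, attachment of intact unit A, and demethylation.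
Stereochemistry: the target has no stereocentre, and the C8–C8' axis carries no descriptor and is formed racemic.

Key step: step 5

Assumption: because the target structure shows no axial descriptor, material racemic at the hindered C8–C8' axis is taken as the goal.

Step 1
Reactants: 1 3-methoxyphenol
Product: 2 1-methoxy-3-(methoxymethoxy)benzene
Conditions: MOMCl, iPr2NEt, CH2Cl2, 0 °C to rt
Reagents that add atoms: chloromethyl methyl ether (MOMCl), COCCl
Why: Base-mediated O-alkylation of a phenol (acetal protection) is routine and installs a group that withstands n-BuLi, directs lithiation strongly and leaves under mild acid that does not touch the methyl ether.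

Step 2
Reactants: 2 1-methoxy-3-(methoxymethoxy)benzene (two molecules)
Product: 4 2,2'-dimethoxy-6,6'-bis(methoxymethoxy)biphenyl, via aryllithium 3 (not isolated)
Conditions: n-BuLi, THF, 0 °C to rt; then anhydrous CuCl2, −78 °C to rt
Reagents that add atoms: none
Why: Directed ortho-metalation occurs at C2 because this C–H is flanked by both the OMe and the OMOM donor, and oxidative homocoupling of the resulting 2,6-dialkoxyaryllithium by divalent copper (transmetalation, then C–C bond formation with reduction to monovalent copper) is an established way to tetra-ortho-oxygenated biphenyls, so the hindered bond that becomes C8–C8' is made while the molecule is still small and base-stable.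

Step 3
Reactants: 4 2,2'-dimethoxy-6,6'-bis(methoxymethoxy)biphenyl
Product: 5 6,6'-dimethoxybiphenyl-2,2'-diol
Conditions: conc. HCl (cat.), MeOH, 50 °C
Reagents that add atoms: none
Why: Acid-catalysed acetal exchange with methanol (MOM cleavage) liberates both phenols, whereas the aryl methyl ethers and the biaryl bond are inert under these conditions.

Step 4
Reactants: 5 6,6'-dimethoxybiphenyl-2,2'-diol; 6 propiolic acid (two equivalents)
Product: 8 6,6'-dimethoxybiphenyl-2,2'-diyl dipropiolate, via O-propioloylisourea 7 (not isolated)
Conditions: DCC, DMAP (cat.), CH2Cl2, −20 °C to 0 °C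
Reagents that add atoms: none
Why: Steglich esterification through the O-acylisourea is the usual entry to aryl propiolates, and low temperature together with only a catalytic amount of DMAP should hold back oxa-Michael addition of the phenol to the activated alkyne.

Step 5
Reactants: 8 6,6'-dimethoxybiphenyl-2,2'-diyl dipropiolate
Product: 10 7,7'-dimethoxy-8,8'-bicoumarin, via mono-coumarin propiolate 9 (not isolated)
Conditions: Pd(OAc)2 (10 mol %), TFA/CH2Cl2 (3:1), 0.02 M, 0 °C to rt
Reagents that add atoms: none
Why: In TFA, Pd(OAc)2 becomes an electrophilic trifluoroacetate of divalent palladium that binds a terminal alkyne; the arene then attacks the terminal alkyne carbon anti to the metal in a Friedel–Crafts sense, rearomatisation leaves a C3-vinylpalladium species, and TFA protodemetalates it and returns the catalyst. The closest known reaction type is the Fujiwara intramolecular hydroarylation of aryl alkynoates, the standard alkyne route to coumarins, here run twice in one flask by way of 9. The pyranone of unit B and the pyranone of unit C each close in the 6-endo-dig mode with formation of C4–C4a. No stereocentre is created and the C8–C8' axis stays racemic. The step needs ortho attack to win over ipso attack, and the substrate secures this: on each ring one ortho carbon is taken up by the biaryl bond, the free one is para to the methoxy donor, and the ipso carbon is only meta to it, so spirocyclisation gains no stabilisation. Dilution should hold back intermolecular hydroarylation, and the reacting carbons lie far from the crowded axis, so the second closure should be as easy as the first.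

Step 6
Reactants: 10 7,7'-dimethoxy-8,8'-bicoumarin
Product: 11 3-bromo-7,7'-dimethoxy-8,8'-bicoumarin
Conditions: NBS (0.8 equiv), MeCN, rt, dark; recovered 10 resubmitted
Reagents that add atoms: N-bromosuccinimide (NBS), O=C1CCC(=O)N1Br
Why: Electrophilic vinylic bromination of a 7-alkoxycoumarin: Br+ adds to C3 because the resulting C4 benzylic cation is stabilised by the para-related 7-OMe group and loss of the C3 proton restores the enoate, C8 is blocked, and since the two C3–H sites are equivalent and electronically insulated by the twisted axis a deficiency of NBS should leave mainly monobromide and unchanged 10.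

Step 7
Reactants: 11 3-bromo-7,7'-dimethoxy-8,8'-bicoumarin; 12 umbelliferone (7-hydroxycoumarin)
Product: 13 7,7'-dimethoxy-3-[(2-oxo-2H-chromen-7-yl)oxy]-8,8'-bicoumarin
Conditions: CuI (10 mol %), N,N-dimethylglycine hydrochloride (30 mol %), Cs2CO3, anhydrous 1,4-dioxane, 90 °C
Reagents that add atoms: none
Why: Ullmann-type copper-catalysed C–O coupling of a vinylic bromide and a phenol, in which the electron-poor C3–Br bond adds oxidatively to the phenoxide of monovalent copper and reductive elimination places oxygen on the carbon that carried bromine, while a dry carbonate base should spare all three lactones.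

Step 8
Reactants: 13 7,7'-dimethoxy-3-[(2-oxo-2H-chromen-7-yl)oxy]-8,8'-bicoumarin
Product: 15 triumbelletin, via bis(dibromoboryl) ether 14 (not isolated)
Conditions: BBr3 (excess), CH2Cl2, −78 °C to rt; then H2O
Reagents that add atoms: none
Why: Lewis-acid cleavage of aryl methyl ethers: bromide attacks only the methyl carbon of the boron-complexed O–CH3 groups (SN2), the C3–O–C7 ether between units B and A is bonded to two sp2 carbons and cannot react this way, and the lactones should be released unchanged when the aryl borates are hydrolysed.

Compound list
1 | 3-methoxyphenol | COc1cccc(O)c1 | starting material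
2 | 1-methoxy-3-(methoxymethoxy)benzene | COCOc1cccc(OC)c1 | intermediate
3 | [2-methoxy-6-(methoxymethoxy)phenyl]lithium | [Li]c1c(OC)cccc1OCOC | intermediate
4 | 2,2'-dimethoxy-6,6'-bis(methoxymethoxy)biphenyl | COCOc1cccc(OC)c1-c1c(OC)cccc1OCOC | intermediate
5 | 6,6'-dimethoxybiphenyl-2,2'-diol | COc1cccc(O)c1-c1c(O)cccc1OC | intermediate
6 | propiolic acid | C#CC(=O)O | starting material
7 | O-propioloyl-N,N'-dicyclohexylisourea | C#CC(=O)OC(=NC1CCCCC1)NC1CCCCC1 | intermediate
8 | 6,6'-dimethoxybiphenyl-2,2'-diyl dipropiolate | C#CC(=O)Oc1cccc(OC)c1-c1c(OC)cccc1OC(=O)C#C | intermediate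
9 | 3-methoxy-2-(7-methoxy-2-oxo-2H-chromen-8-yl)phenyl propiolate | COc1ccc2ccc(=O)oc2c1-c1c(OC)cccc1OC(=O)C#C | intermediate
10 | 7,7'-dimethoxy-8,8'-bicoumarin | COc1ccc2ccc(=O)oc2c1-c1c(OC)ccc2ccc(=O)oc12 | intermediate
11 | 3-bromo-7,7'-dimethoxy-8,8'-bicoumarin (racemic axis) | COc1ccc2cc(Br)c(=O)oc2c1-c1c(OC)ccc2ccc(=O)oc12 | intermediate
12 | umbelliferone (7-hydroxycoumarin) | O=c1ccc2ccc(O)cc2o1 | starting material
13 | 7,7'-dimethoxy-3-[(2-oxo-2H-chromen-7-yl)oxy]-8,8'-bicoumarin (racemic axis) | O=c1ccc2ccc(Oc3cc4ccc(OC)c(-c5c(OC)ccc6ccc(=O)oc56)c4oc3=O)cc2o1 | intermediate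
14 | 7,7'-bis(dibromoboryloxy)-3-[(2-oxo-2H-chromen-7-yl)oxy]-8,8'-bicoumarin | O=c1ccc2ccc(Oc3cc4ccc(OB(Br)Br)c(-c5c(OB(Br)Br)ccc6ccc(=O)oc56)c4oc3=O)cc2o1 | intermediate
15 | triumbelletin, 7,7'-dihydroxy-3-[(2-oxo-2H-chromen-7-yl)oxy]-8,8'-bicoumarin (racemic axis) | O=c1ccc2ccc(Oc3cc4ccc(O)c(-c5c(O)ccc6ccc(=O)oc56)c4oc3=O)cc2o1 | target

Total step count: 8. Longest linear sequence: 8 steps, from 3-methoxyphenol 1 to triumbelletin 15. Propiolic acid 6 and umbelliferone 12 enter as purchased.

Steps most likely to fail

Step 7 (C–O coupling).
- What may go wrong: conjugate addition of the phenoxide at C4 followed by loss of HBr (cine substitution), base-induced opening and ring contraction of the α-bromolactone, or slow turnover because the phenoxide of 12 is electron-poor.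
- Fallback: it sets out from 11 and returns at 13, and it reverses the roles of the partners. Miyaura borylation of 11 (PdCl2(dppf), B2pin2, KOAc, dioxane, 80 °C) should give 7,7'-dimethoxy-3-(4,4,5,5-tetramethyl-1,3,2-dioxaborolan-2-yl)-8,8'-bicoumarin F1. A Chan–Lam oxidative coupling of this alkenylboronate and 12 (Cu(OAc)2, pyridine, 4 Å molecular sieves, air, CH2Cl2, rt) should then deliver 13.
- Why it helps: no leaving group remains at C3, so cine substitution is impossible. The medium is close to neutral at room temperature, which protects the lactones.

Step 6 (desymmetrising bromination).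
- What may go wrong: further bromination at C3' of the second half, competing attack at C6, and difficult separation of species that differ by a single bromine atom.
- Fallback: it sets out from 10 and returns at 13, and it moves the symmetry-breaking event into the coupling. Excess NBS in MeCN should drive 10 fully to 3,3'-dibromo-7,7'-dimethoxy-8,8'-bicoumarin F2, so the bromination need not be stopped halfway. The conditions of step 7 with a deficiency of 12 should give 3'-bromo-7,7'-dimethoxy-3-[(2-oxo-2H-chromen-7-yl)oxy]-8,8'-bicoumarin F3. The surplus vinylic bromide is then removed by formate hydrodebromination at zerovalent palladium (Pd(PPh3)4, HCO2H, Et3N, DMF, 60 °C) to give 13.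
- Why it helps: F3 differs from F2 by a whole coumarin unit and should separate easily, and unreacted F2 can be reused.

Step 5 (double hydroarylation).
- What may go wrong: stalling after the first ring closure, acidolysis of the aryl ester, addition of TFA to the alkyne, or intermolecular hydroarylation leading to oligomers.
- Fallback: it sets out from 5 and returns at 10, and it builds both pyranones by carbonyl olefination. Twofold magnesium-mediated ortho-formylation (MgCl2, Et3N, paraformaldehyde, MeCN, reflux) can only strike the single free ortho carbon of each phenol and should give 2,2'-dihydroxy-6,6'-dimethoxybiphenyl-3,3'-dicarbaldehyde F4. A twofold Wittig reaction using Ph3P=CHCO2Et in N,N-diethylaniline at reflux should pass through diethyl (2E,2'E)-3,3'-(2,2'-dihydroxy-6,6'-dimethoxybiphenyl-3,3'-diyl)diacrylate F5. At that temperature F5 isomerises and lactonises in the same pot to 10.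

Further compounds
F1 | step 7 | 7,7'-dimethoxy-3-(4,4,5,5-tetramethyl-1,3,2-dioxaborolan-2-yl)-8,8'-bicoumarin | COc1ccc2cc(B3OC(C)(C)C(C)(C)O3)c(=O)oc2c1-c1c(OC)ccc2ccc(=O)oc12
F2 | step 6 | 3,3'-dibromo-7,7'-dimethoxy-8,8'-bicoumarin | COc1ccc2cc(Br)c(=O)oc2c1-c1c(OC)ccc2cc(Br)c(=O)oc12
F3 | step 6 | 3'-bromo-7,7'-dimethoxy-3-[(2-oxo-2H-chromen-7-yl)oxy]-8,8'-bicoumarin | O=c1ccc2ccc(Oc3cc4ccc(OC)c(-c5c(OC)ccc6cc(Br)c(=O)oc56)c4oc3=O)cc2o1
F4 | step 5 | 2,2'-dihydroxy-6,6'-dimethoxybiphenyl-3,3'-dicarbaldehyde | COc1ccc(C=O)c(O)c1-c1c(OC)ccc(C=O)c1O
F5 | step 5 | diethyl (2E,2'E)-3,3'-(2,2'-dihydroxy-6,6'-dimethoxybiphenyl-3,3'-diyl)diacrylate | CCOC(=O)/C=C/c1ccc(OC)c(-c2c(OC)ccc(/C=C/C(=O)OCC)c2O)c1O
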